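(The constants were set for the occasion; the flask was simulated.)

A small charge of free enzyme has to carry a starting material through a two-half cycle while the second substrate reaches the solution by dissolving from a solid.

    starting material + free enzyme ⇌ first complex (K1 = 10 M⁻¹, k1 = 85300 M⁻¹ min⁻¹)
    first complex → loaded enzyme + first product (k2 = 105 min⁻¹)
    second substrate + loaded enzyme ⇌ second complex (K3 = 91.6 M⁻¹, k3 = 25900 M⁻¹ min⁻¹)
    second complex → free enzyme + target (k4 = 87.0 min⁻¹)
    solid second substrate ⇌ second substrate, rate k5*(cs5 - [second substrate]) while solid is left; crystals form when [second substrate] > cs5 (cs5 = 19 mM, k5 = 0.0406 min⁻¹)

starting material 0.053 M; solid second substrate 1.50 equiv; free enzyme 0.02 mol%; time 80 min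

- as a solid, counted per litre of solution: solid second substrate
- at the start none of the solid second substrate is in solution
- run time (flask): 80 min

- how much target there is at 80 min, in percent of the starting material charged
- the change that raises the amount of target at 80 min, in percent of the starting material charged most ("none" if none brings more than 2 percentage points) (Sunday's / Saturday's / Tuesday's / none)
- amount of target at 80 min, in percent of the starting material charged, after Sunday's

- Sunday's: doubling the amount of free enzyme, all else as stated
- Saturday's: doubling the dissolution coefficient of step 5, all else as stated
- Tuesday's: doubling the solubility in step 5, all else as stated

With 1.50 equiv of solid, the starting material is the limiting reagent, so the end state is a flask of target and the question is how fast it is approached. I count speed by the round time, the inverse of the turnover frequency: each half of the cycle costs the inverse of its chemical rate constant plus a binding term that goes as one over its substrate's concentration. Holding the starting material at its charge, the parts without second substrate come to 0.0392 min, and the second-substrate term at solubility to 0.00864 min, so a round takes 0.0478 min. The bench rule says that excess solid keeps its solution saturated, and then 1.06 × 10⁻⁵ M of enzyme would make 33.4% of the charge in 80 min.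

The border of that rule is the demand ratio D = 0.287, what the enzyme draws at saturation divided by dissolution coefficient times solubility, the most the solid delivers into an empty solution. At a D of this size I stop trusting the rule: in my reckoning the second substrate levels off below solubility by the fraction D, at 0.0135 M, and the round lengthens to 0.0513 min. The solution also has to fill, so I book half of the inverse dissolution coefficient, 12.3 min, as lost time. My reckoning gives 26.4%. Sunday's, doubling the free enzyme, takes D to 0.574 and gives 45.5%; Saturday's, doubling the dissolution coefficient, gives 30.0%; Tuesday's, doubling the solubility, with D at 0.158, gives 30.5%. My choice is Sunday's.

The forecast says 26.4%, Sunday's and 46.5%, holding that “Rate is nearly proportional to enzyme and dissolution keeps up reasonably well”.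

The simulation gives 26.4%, Sunday's and 46.6%, a gain of 20 percentage points against 2.3 points for Saturday's and 4.4 points for Tuesday's; the simulated amount of target moves 5 points at a loading of 0.016 mol% or 0.024 mol%. In this flask the second substrate reads 0.0139 M at 80.0 min, against my level of 0.0135 M. The neighbouring flask is the same charge read at 30 min: filling towards that level puts the second substrate at 0.009537 M, and the lost time gives 6.89% target, while that flask holds the second substrate at 0.0105 M and target at 8.61%.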